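## Retrosynthetic overview

1. Ring C: cut O1–C2. This leads back to a 2'-O-protected trans-(αR,βS)-epoxy ketone. Closure is a 6-endo opening at the p-oxybenzylic carbon, and the Cα–O bond is never broken.
2. Oxirane: cut C2–C3 and the Cα–O bond. This gives an aryl chloromethyl ketone (A ring) and a benzaldehyde (B ring), joined by a catalytic asymmetric Darzens reaction. Fragment union, both stereocentres, the oxirane and ring C all arise in one flask operation.
3. A-ring ketone: made from symmetric 4,6-dibromoresorcinol by two successive Br–Li exchanges (prenyl bromide, then ClCH2CON(OMe)Me). This places the prenyl group at the future C6 without ambiguity.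
4. B-ring aldehyde: ortho C-prenylation of 4-hydroxybenzaldehyde, then MOM protection.
5. Ring order: arenes A and B are bought. The oxirane forms first and the dihydropyranone ring C second, in the same pot, and the oxirane is consumed in making ring C.

The pseudo-enantiomer of the phase-transfer catalyst (quinine- or quinidine-derived) that gives the (2R,3S)-epoxide is the one used. The sense of induction is checked by the CD sign in the first run.

## Route

Step 1
Reactants: 1 4,6-dibromoresorcinol (4,6-dibromobenzene-1,3-diol)
Product: 2 1,5-dibromo-2,4-bis(methoxymethoxy)benzene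
Conditions: MOMCl (2.4 equiv), K2CO3 (3 equiv), acetone, 0 °C → rt
Reagents that add atoms: chloromethyl methyl ether (MOMCl), COCCl
Why: Williamson-type O-alkylation (MOM acetal protection) of both acidic bromophenol OH groups gives ethers that survive BuLi and LiOH, stabilise an ortho-lithium and leave under mild acid at the end.

Step 2
Reactants: 2 1,5-dibromo-2,4-bis(methoxymethoxy)benzene; 3 prenyl bromide (1-bromo-3-methylbut-2-ene)
Product: 5 1-bromo-2,4-bis(methoxymethoxy)-5-(3-methylbut-2-enyl)benzene, via aryllithium 4 (not isolated)
Conditions: n-BuLi (1.0 equiv), THF, −78 °C, 30 min; then 3 (1.1 equiv), CuBr·SMe2 (10 mol %), −78 → 0 °C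
Reagents that add atoms: none
Why: Bromine–lithium exchange on the symmetric dibromide (both Br equivalent) stops at the OMOM-chelated monolithio stage, and Cu-catalysed SN2 allylation at the primary carbon of prenyl bromide fixes the prenyl group at the future C6.

Step 3
Reactants: 5 1-bromo-2,4-bis(methoxymethoxy)-5-(3-methylbut-2-enyl)benzene; 6 2-chloro-N-methoxy-N-methylacetamide
Product: 8 2-chloro-1-[2,4-bis(methoxymethoxy)-5-(3-methylbut-2-enyl)phenyl]ethanone, via aryllithium 7 (not isolated)
Conditions: n-BuLi (1.05 equiv), THF, −78 °C, 20 min; then 6 (1.2 equiv), −78 °C, 1 h; AcOH quench at −78 °C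
Reagents that add atoms: none
Why: In this Weinreb ketone synthesis after a second Br–Li exchange, the chelated tetrahedral adduct blocks over-addition and holds the C–Cl bond intact until the cold acidic quench releases the α-chloroketone.

Step 4
Reactants: 9 4-hydroxybenzaldehyde; 3 prenyl bromide
Product: 10 4-hydroxy-3-(3-methylbut-2-enyl)benzaldehyde
Conditions: KOH (1.1 equiv), H2O, rt, 24 h
Reagents that add atoms: none
Why: In this ortho C-alkylation of an ambident phenoxide, water hydrogen-bonds the oxygen and steers attack to carbon, the two ortho positions are equivalent, and the neutral O-prenyl ether by-product is removed by base extraction (modest yield, one step).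

Step 5
Reactants: 10 4-hydroxy-3-(3-methylbut-2-enyl)benzaldehyde
Product: 11 4-(methoxymethoxy)-3-(3-methylbut-2-enyl)benzaldehyde
Conditions: MOMCl (1.3 equiv), K2CO3 (2 equiv), acetone, 0 °C → rt
Reagents that add atoms: chloromethyl methyl ether (MOMCl), COCCl
Why: MOM acetal protection by Williamson-type O-alkylation removes the phenoxide that would otherwise deactivate the aldehyde as a vinylogous carboxylate under the basic Darzens conditions.

Step 6
Reactants: 8 2-chloro-1-[2,4-bis(methoxymethoxy)-5-(3-methylbut-2-enyl)phenyl]ethanone; 11 4-(methoxymethoxy)-3-(3-methylbut-2-enyl)benzaldehyde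
Product: 13 lespeflorin B1 [(2R,3R)-3,7-dihydroxy-2-[4-hydroxy-3-(3-methylbut-2-enyl)phenyl]-6-(3-methylbut-2-enyl)chroman-4-one], via trans-epoxy ketone 12 (not isolated)
Conditions: N-[3,5-bis(trifluoromethyl)benzyl]-9-O-benzylcupreinium or -cupreidinium bromide (10 mol %, whichever series gives the drawn configuration of 12), LiOH·H2O (3 equiv), CH2Cl2, 0 °C, 24–48 h; then MeOH, conc. HCl (to ca. 1 M), 40 °C, 3 h, same flask; one recrystallisation
Reagents that add atoms: none
Why: Proposed new method: the chiral ammonium chloroenolate of 8 adds to the catalyst-bound aldehyde 11 and the anti-chlorohydrin alkoxide closes by internal SN2 to the trans-(2R,3S)-oxirane 12, which sets C3 as R, after which acidifying the same flask strips the three MOM acetals and the freed 2'-OH opens the p-oxybenzylic oxirane carbon 6-endo with inversion (or via the benzylic cation/p-quinone methide, which collapses to the diequatorial 2,3-trans product) while the Cα–O bond stays intact, so C2 becomes R; the closest known reaction types are the asymmetric phase-transfer Darzens condensation of aryl chloromethyl ketones with aromatic aldehydes and the HCl/MeOH cyclisation of 2'-OMOM chalcone epoxides to trans-dihydroflavonols, here merged so that the silica-sensitive epoxide is never handled and no electrophilic oxidant meets the prenyl alkenes.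

## Compound list

1 | 4,6-dibromoresorcinol | Oc1cc(O)c(Br)cc1Br | starting material
2 | 1,5-dibromo-2,4-bis(methoxymethoxy)benzene | COCOc1cc(OCOC)c(Br)cc1Br | intermediate
3 | prenyl bromide (1-bromo-3-methylbut-2-ene) | CC(C)=CCBr | starting material
4 | 5-bromo-2,4-bis(methoxymethoxy)phenyllithium | [Li]c1cc(Br)c(OCOC)cc1OCOC | intermediate
5 | 1-bromo-2,4-bis(methoxymethoxy)-5-(3-methylbut-2-enyl)benzene | COCOc1cc(OCOC)c(CC=C(C)C)cc1Br | intermediate
6 | 2-chloro-N-methoxy-N-methylacetamide | CON(C)C(=O)CCl | starting material
7 | 2,4-bis(methoxymethoxy)-5-(3-methylbut-2-enyl)phenyllithium | [Li]c1cc(CC=C(C)C)c(OCOC)cc1OCOC | intermediate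
8 | 2-chloro-1-[2,4-bis(methoxymethoxy)-5-(3-methylbut-2-enyl)phenyl]ethanone | COCOc1cc(OCOC)c(CC=C(C)C)cc1C(=O)CCl | intermediate
9 | 4-hydroxybenzaldehyde | O=Cc1ccc(O)cc1 | starting material
10 | 4-hydroxy-3-(3-methylbut-2-enyl)benzaldehyde | CC(C)=CCc1cc(C=O)ccc1O | intermediate
11 | 4-(methoxymethoxy)-3-(3-methylbut-2-enyl)benzaldehyde | CC(C)=CCc1cc(C=O)ccc1OCOC | intermediate
12 | [2,4-bis(methoxymethoxy)-5-(3-methylbut-2-enyl)phenyl][(2R,3S)-3-[4-(methoxymethoxy)-3-(3-methylbut-2-enyl)phenyl]oxiran-2-yl]methanone (trans) | COCOc1cc(OCOC)c(CC=C(C)C)cc1C(=O)[C@@H]2O[C@H]2c3ccc(OCOC)c(CC=C(C)C)c3 | intermediate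
13 | lespeflorin B1, (2R,3R)-trans | CC(C)=CCc1cc([C@H]2Oc3cc(O)c(CC=C(C)C)cc3C(=O)[C@@H]2O)ccc1O | target

## Step count and risks

Total step count: 6. The catalyst is made separately from quinine or quinidine and is not counted.
Longest linear sequence: 4 (steps 1, 2, 3, 6).

**Step 6 (highest risk).**
- The electron-rich aldehyde and the ortho-substituted chloroketone may give low conversion or ee.
- The acid stage may touch the prenyl groups.
- The fallback sets out from bromide 5 and comes back at epoxy ketone 12.
- Bromine–lithium exchange on 5 and acylation with N-methoxy-N-methylacetamide give the methyl ketone 1-[2,4-bis(methoxymethoxy)-5-(3-methylbut-2-enyl)phenyl]ethanone F1.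
- Claisen–Schmidt condensation of this ketone with aldehyde 11 (KOH, EtOH, rt) gives (E)-1-[2,4-bis(methoxymethoxy)-5-(3-methylbut-2-enyl)phenyl]-3-[4-(methoxymethoxy)-3-(3-methylbut-2-enyl)phenyl]prop-2-en-1-one F2.
- Juliá–Colonna epoxidation (poly-L-leucine, urea–H2O2, DBU, THF, rt) is a nucleophilic oxidation that ignores the prenyl alkenes. It gives 12, which then goes through the acid stage of step 6 as before.

**Step 4.**
- O-alkylation and dialkylation compete, so the yield may be poor.
- The fallback sets out from 9 and comes back at 10.
- Pd(0)-catalysed O-tert-prenylation of 9 (isobutyl 2-methylbut-3-en-2-yl carbonate, Pd(PPh3)4, THF, 0 °C) gives 4-(2-methylbut-3-en-2-yloxy)benzaldehyde F3.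
- Its aromatic Claisen rearrangement (N,N-diethylaniline, 180 °C) transposes the allyl unit and delivers the linear ortho-prenyl phenol 10.

**Step 2.**
- Possible problems are protonation of the aryllithium, SN2' attack and some double exchange.
- The fallback sets out from 2 and comes back at 5, and it reverses the polarity of the partners.
- Pd-catalysed Stille coupling of 2 (2 equiv, excess recovered) with tributyl(3-methylbut-2-enyl)stannane (Pd(PPh3)4, DMF, 90 °C) gives 5 directly.
- It makes no compound outside the list (F0).

## Further compounds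

F1 | step 6 | 1-[2,4-bis(methoxymethoxy)-5-(3-methylbut-2-enyl)phenyl]ethanone | COCOc1cc(OCOC)c(CC=C(C)C)cc1C(C)=O
F2 | step 6 | (E)-1-[2,4-bis(methoxymethoxy)-5-(3-methylbut-2-enyl)phenyl]-3-[4-(methoxymethoxy)-3-(3-methylbut-2-enyl)phenyl]prop-2-en-1-one | COCOc1cc(OCOC)c(CC=C(C)C)cc1C(=O)/C=C/c2ccc(OCOC)c(CC=C(C)C)c2
F3 | step 4 | 4-(2-methylbut-3-en-2-yloxy)benzaldehyde | C=CC(C)(C)Oc1ccc(C=O)cc1
F0 | step 2 | none | none
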